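## Retrosynthetic overview

1. The target is prostaglandin E2 1,15-lactone 11-acetate. The acetate is put on last, after removal of a silyl group from the C11 oxygen.
2. The 13-membered lactone is opened at the C5=C6 Z-alkene: Lindlar semihydrogenation of a cycloalkyne, which comes from ring-closing alkyne metathesis of a diyne ester (C15 hept-5-ynoate plus a C8 but-2-ynyl group).
3. The diyne ester comes from a Steglich esterification and a three-component coupling: 4-silyloxycyclopentenone, a C13–C20 vinyl metal and a propargylic iodide.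
4. The four building blocks are made in parallel: the enone from a meso diacetate (enzymatic desymmetrisation), the vinyl iodide from hexanoyl chloride and acetylene (CBS reduction), hept-5-ynoic acid from hex-5-ynoic acid, and 1-iodobut-2-yne from the bromide.
5. Ring order: the cyclopentane ring is carried in from the meso starting material and is never formed in the route; the macrolactone ring is the only ring formed, by the alkyne metathesis.

Assumption: each numbered step ends with an isolated product; enzymes, catalysts, solvents and work-up reagents carry no compound number.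

## Route

**Step 1**
Reactants: 1 hexanoyl chloride; 2 acetylene
Product: 3 (E)-1-chlorooct-1-en-3-one
Conditions: AlCl3 (1.1 equiv), acetylene stream, CH2Cl2, 0 °C; ice/HCl quench
Reagents that add atoms: none
Why: Friedel–Crafts-type acylation of acetylene, in which the acylium ion adds to the alkyne and chloride from the acid chloride (via AlCl4−) caps the vinyl cation to give the conjugated, thermodynamically favoured E β-chlorovinyl ketone, AlCl3 acting only as Lewis acid.

**Step 2**
Reactants: 3 (E)-1-chlorooct-1-en-3-one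
Product: 4 (E)-1-iodooct-1-en-3-one
Conditions: NaI (2 equiv), acetone, reflux, dark
Reagents that add atoms: sodium iodide, [Na+].[I-]
Why: Finkelstein-type halide exchange by conjugate addition–elimination at the β-carbon, driven by precipitation of NaCl and returning the more stable E isomer.

**Step 3**
Reactants: 4 (E)-1-iodooct-1-en-3-one
Product: 6 (S,E)-1-iodooct-1-en-3-ol, via catecholborate ester 5 (not isolated)
Conditions: (R)-2-methyl-CBS-oxazaborolidine (10 mol %), catecholborane (1.5 equiv), toluene, −78 °C; then H2O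
Reagents that add atoms: none
Why: Corey–Bakshi–Shibata reduction in which the (R)-oxazaborolidine treats the iodovinyl group as the large substituent and delivers hydride to the face that gives the (S)-carbinol (C15 of the target); any minor enantiomer is removed later as the separable 15-epi diastereomer after step 11.

**Step 4**
Reactants: 6 (S,E)-1-iodooct-1-en-3-ol
Product: 7 (S,E)-triethyl[(1-iodooct-1-en-3-yl)oxy]silane
Conditions: Et3SiCl (1.2 equiv), imidazole (2 equiv), DMF, 0 °C → rt
Reagents that add atoms: chlorotriethylsilane, CC[Si](Cl)(CC)CC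
Why: Imidazole-mediated silylation of a secondary alcohol without touching the stereocentre; the triethylsilyl ether is chosen because it can later be cleaved in the presence of the ring tert-butyldimethylsilyl ether.

**Step 5**
Reactants: 8 cis-cyclopent-4-ene-1,3-diyl diacetate (meso)
Product: 9 (1R,4S)-4-hydroxycyclopent-2-en-1-yl acetate
Conditions: electric eel acetylcholinesterase, NaH2PO4/Na2HPO4 buffer (pH 6.9), rt
Reagents that add atoms: none
Why: Enzymatic desymmetrisation of a meso diester, in which the esterase hydrolyses only the acetate on the (S)-configured carbon and so fixes the absolute configuration of the future C11 in high ee.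

**Step 6**
Reactants: 9 (1R,4S)-4-hydroxycyclopent-2-en-1-yl acetate
Product: 10 (R)-4-oxocyclopent-2-en-1-yl acetate
Conditions: Dess–Martin periodinane (1.2 equiv), CH2Cl2, 0 °C → rt
Reagents that add atoms: none
Why: Dess–Martin oxidation of the allylic alcohol under non-basic conditions gives the enone while the acetate-bearing stereocentre is neither epimerised nor eliminated.

**Step 7**
Reactants: 10 (R)-4-oxocyclopent-2-en-1-yl acetate
Product: 11 (R)-4-hydroxycyclopent-2-en-1-one
Conditions: wheat germ lipase, NaH2PO4/Na2HPO4 buffer (pH 5), rt, 5–7 d; continuous extraction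
Reagents that add atoms: none
Why: Lipase-catalysed ester hydrolysis at slightly acidic pH removes the acetate without the β-elimination and racemisation that chemical base would cause in this 4-acyloxy enone.

**Step 8**
Reactants: 11 (R)-4-hydroxycyclopent-2-en-1-one
Product: 12 (R)-4-[(tert-butyldimethylsilyl)oxy]cyclopent-2-en-1-one
Conditions: t-BuMe2SiCl (1.2 equiv), Et3N, DMAP (cat.), CH2Cl2, 0 °C → rt
Reagents that add atoms: tert-butyldimethylsilyl chloride, CC(C)(C)[Si](C)(C)Cl
Why: Standard O-silylation with retention; the bulky silyl ether later directs the conjugate addition to the opposite ring face and is a poor leaving group toward β-elimination.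

**Step 9**
Reactants: 13 hex-5-ynoic acid
Product: 16 hept-5-ynoic acid, via dilithium dianion 14 (not isolated), via lithium hept-5-ynoate 15 (not isolated)
Conditions: n-BuLi (2.1 equiv), THF/DMPU, −78 → 0 °C; MeI (1.1 equiv), −78 °C → rt; then 1 M HCl
Reagents that add atoms: iodomethane, CI
Why: Dianion alkylation, in which the acetylide carbon is far more nucleophilic than the carboxylate oxygen so that one equivalent of MeI caps the alkyne with the methyl group needed for alkyne metathesis.

**Step 10**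
Reactants: 17 1-bromobut-2-yne
Product: 18 1-iodobut-2-yne
Conditions: NaI (1.5 equiv), acetone, rt, dark
Reagents that add atoms: sodium iodide, [Na+].[I-]
Why: Finkelstein reaction driven by precipitation of NaBr gives the more reactive propargylic iodide needed for enolate trapping.

**Step 11**
Reactants: 7 (S,E)-triethyl[(1-iodooct-1-en-3-yl)oxy]silane; 12 (R)-4-[(tert-butyldimethylsilyl)oxy]cyclopent-2-en-1-one; 18 1-iodobut-2-yne
Product: 22 (2R,3R,4R)-2-(but-2-yn-1-yl)-4-[(tert-butyldimethylsilyl)oxy]-3-[(S,E)-3-[(triethylsilyl)oxy]oct-1-en-1-yl]cyclopentan-1-one, via vinyllithium 19 (not isolated), via lithium zincate 20 (not isolated), via lithium enolate 21 (not isolated)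
Conditions: 7, t-BuLi (2.0 equiv), Et2O, −78 °C; Me2Zn (1.0 equiv), THF, −78 → 0 °C; 12, −78 °C; HMPA, 18 (5 equiv), −78 → −40 °C; aq. NH4Cl
Reagents that add atoms: none
Why: Noyori three-component coupling, in which iodine–lithium exchange with retention of E geometry and zincate formation are followed by conjugate addition anti to the silyloxy group (sets C12) and by alkylation of the regiodefined enolate anti to the new vinyl group (sets C8), giving the all-trans ring.

**Step 12**
Reactants: 22 (2R,3R,4R)-2-(but-2-yn-1-yl)-4-[(tert-butyldimethylsilyl)oxy]-3-[(S,E)-3-[(triethylsilyl)oxy]oct-1-en-1-yl]cyclopentan-1-one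
Product: 23 (2R,3R,4R)-2-(but-2-yn-1-yl)-4-[(tert-butyldimethylsilyl)oxy]-3-[(S,E)-3-hydroxyoct-1-en-1-yl]cyclopentan-1-one
Conditions: AcOH/THF/H2O (3:1:1), 0 °C → rt, monitored by TLC
Reagents that add atoms: none
Why: Selective acidic solvolysis of silyl ethers, the triethylsilyl ether cleaving much faster than the tert-butyldimethylsilyl ether, under conditions too mild to dehydrate the β-silyloxy ketone.

**Step 13**
Reactants: 23 (2R,3R,4R)-2-(but-2-yn-1-yl)-4-[(tert-butyldimethylsilyl)oxy]-3-[(S,E)-3-hydroxyoct-1-en-1-yl]cyclopentan-1-one; 16 hept-5-ynoic acid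
Product: 25 (S,E)-1-[(1R,2R,5R)-2-(but-2-yn-1-yl)-5-[(tert-butyldimethylsilyl)oxy]-3-oxocyclopentyl]oct-1-en-3-yl hept-5-ynoate, via O-acylisourea 24 (not isolated)
Conditions: 16 (1.5 equiv), DCC (1.5 equiv), DMAP (0.2 equiv), CH2Cl2, 0 °C → rt
Reagents that add atoms: none
Why: Steglich esterification acylates the C15 oxygen without breaking the C15–O bond, so the (S) configuration is retained and both methyl-capped alkynes are in place.

**Step 14**
Reactants: 25 (S,E)-1-[(1R,2R,5R)-2-(but-2-yn-1-yl)-5-[(tert-butyldimethylsilyl)oxy]-3-oxocyclopentyl]oct-1-en-3-yl hept-5-ynoate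
Product: 26 (8R,11R,12R,13E,15S)-11-[(tert-butyldimethylsilyl)oxy]-9-oxoprost-13-en-5-yno-1,15-lactone (13-membered cycloalkyne fused to the cyclopentanone at C8/C12)
Conditions: Mo(≡C-C6H4-4-OMe)(OSiPh3)3 (5 mol %), 5 Å MS, toluene (2 mM), rt → 50 °C
Reagents that add atoms: none
Why: Ring-closing alkyne metathesis closes the 13-membered ring at C5≡C6; the molybdenum alkylidyne ignores the E-alkene, ketone, ester and silyl ether, and the sieves trap the released but-2-yne, which together with high dilution drives cyclisation over oligomerisation.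

**Step 15**
Reactants: 26 (8R,11R,12R,13E,15S)-11-[(tert-butyldimethylsilyl)oxy]-9-oxoprost-13-en-5-yno-1,15-lactone
Product: 27 (5Z,8R,11R,12R,13E,15S)-11-[(tert-butyldimethylsilyl)oxy]-9-oxoprosta-5,13-dieno-1,15-lactone
Conditions: H2 (1 atm), Pd/CaCO3 poisoned with Pb(OAc)2 (Lindlar catalyst), quinoline, CH2Cl2/hexane, rt
Reagents that add atoms: none
Why: Lindlar semihydrogenation adds hydrogen syn to the alkyne and stops at the alkene, so C5=C6 is formed purely Z while the E-alkene and ketone are untouched.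

**Step 16**
Reactants: 27 (5Z,8R,11R,12R,13E,15S)-11-[(tert-butyldimethylsilyl)oxy]-9-oxoprosta-5,13-dieno-1,15-lactone
Product: 28 (5Z,8R,11R,12R,13E,15S)-11-hydroxy-9-oxoprosta-5,13-dieno-1,15-lactone (prostaglandin E2 1,15-lactone)
Conditions: 48% aq. HF, MeCN, 0 °C
Reagents that add atoms: none
Why: Fluoride-driven desilylation in a weakly acidic, non-basic medium frees the C11 hydroxyl without E1cB dehydration of the β-hydroxy ketone or opening of the lactone.

**Step 17**
Reactants: 28 (5Z,8R,11R,12R,13E,15S)-11-hydroxy-9-oxoprosta-5,13-dieno-1,15-lactone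
Product: 29 (5Z,8R,11R,12R,13E,15S)-11-acetoxy-9-oxoprosta-5,13-dieno-1,15-lactone (prostaglandin E2 1,15-lactone 11-acetate, CNP0241847.1)
Conditions: Ac2O (3 equiv), pyridine, 0 °C → rt, no DMAP
Reagents that add atoms: acetic anhydride, CC(=O)OC(C)=O
Why: O-Acetylation of the secondary alcohol with retention at C11, kept cold and free of stronger base so that acyl transfer outruns β-elimination to the cyclopentenone.

## Compound list

1 | hexanoyl chloride | CCCCCC(Cl)=O | starting material
2 | acetylene | C#C | starting material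
3 | (E)-1-chlorooct-1-en-3-one | CCCCCC(=O)/C=C/Cl | intermediate
4 | (E)-1-iodooct-1-en-3-one | CCCCCC(=O)/C=C/I | intermediate
5 | 2-{[(S,E)-1-iodooct-1-en-3-yl]oxy}-1,3,2-benzodioxaborole | CCCCC[C@H](OB1Oc2ccccc2O1)/C=C/I | intermediate
6 | (S,E)-1-iodooct-1-en-3-ol | CCCCC[C@H](O)/C=C/I | intermediate
7 | (S,E)-triethyl[(1-iodooct-1-en-3-yl)oxy]silane | CCCCC[C@H](O[Si](CC)(CC)CC)/C=C/I | intermediate
8 | cis-cyclopent-4-ene-1,3-diyl diacetate (meso, 1R,3S) | CC(=O)O[C@@H]1C=C[C@H](OC(C)=O)C1 | starting material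
9 | (1R,4S)-4-hydroxycyclopent-2-en-1-yl acetate (cis) | O[C@@H]1C=C[C@H](OC(C)=O)C1 | intermediate
10 | (R)-4-oxocyclopent-2-en-1-yl acetate | O=C1C=C[C@H](OC(C)=O)C1 | intermediate
11 | (R)-4-hydroxycyclopent-2-en-1-one | O=C1C=C[C@H](O)C1 | intermediate
12 | (R)-4-[(tert-butyldimethylsilyl)oxy]cyclopent-2-en-1-one | O=C1C=C[C@H](O[Si](C)(C)C(C)(C)C)C1 | intermediate
13 | hex-5-ynoic acid | C#CCCCC(=O)O | starting material
14 | dilithium salt of hex-5-ynoic acid (acetylide carboxylate dianion) | [Li]C#CCCCC(=O)O[Li] | intermediate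
15 | lithium hept-5-ynoate | CC#CCCCC(=O)O[Li] | intermediate
16 | hept-5-ynoic acid | CC#CCCCC(=O)O | intermediate
17 | 1-bromobut-2-yne | CC#CCBr | starting material
18 | 1-iodobut-2-yne | CC#CCI | intermediate
19 | [(S,E)-3-[(triethylsilyl)oxy]oct-1-en-1-yl]lithium | CCCCC[C@H](O[Si](CC)(CC)CC)/C=C/[Li] | intermediate
20 | lithium dimethyl[(S,E)-3-[(triethylsilyl)oxy]oct-1-en-1-yl]zincate | [Li+].CCCCC[C@H](O[Si](CC)(CC)CC)/C=C/[Zn-](C)C | intermediate
21 | lithium (3R,4R)-4-[(tert-butyldimethylsilyl)oxy]-3-[(S,E)-3-[(triethylsilyl)oxy]oct-1-en-1-yl]cyclopent-1-en-1-olate (Me2Zn still present) | CCCCC[C@H](O[Si](CC)(CC)CC)/C=C/[C@H]1[C@H](O[Si](C)(C)C(C)(C)C)CC(O[Li])=C1 | intermediate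
22 | (2R,3R,4R)-2-(but-2-yn-1-yl)-4-[(tert-butyldimethylsilyl)oxy]-3-[(S,E)-3-[(triethylsilyl)oxy]oct-1-en-1-yl]cyclopentan-1-one | CCCCC[C@H](O[Si](CC)(CC)CC)/C=C/[C@H]1[C@H](O[Si](C)(C)C(C)(C)C)CC(=O)[C@@H]1CC#CC | intermediate
23 | (2R,3R,4R)-2-(but-2-yn-1-yl)-4-[(tert-butyldimethylsilyl)oxy]-3-[(S,E)-3-hydroxyoct-1-en-1-yl]cyclopentan-1-one | CCCCC[C@H](O)/C=C/[C@H]1[C@H](O[Si](C)(C)C(C)(C)C)CC(=O)[C@@H]1CC#CC | intermediate
24 | O-(hept-5-ynoyl)-N,N'-dicyclohexylisourea | CC#CCCCC(=O)OC(=NC1CCCCC1)NC1CCCCC1 | intermediate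
25 | (S,E)-1-[(1R,2R,5R)-2-(but-2-yn-1-yl)-5-[(tert-butyldimethylsilyl)oxy]-3-oxocyclopentyl]oct-1-en-3-yl hept-5-ynoate | CCCCC[C@H](OC(=O)CCCC#CC)/C=C/[C@H]1[C@H](O[Si](C)(C)C(C)(C)C)CC(=O)[C@@H]1CC#CC | intermediate
26 | (8R,11R,12R,13E,15S)-11-[(tert-butyldimethylsilyl)oxy]-9-oxoprost-13-en-5-yno-1,15-lactone | CCCCC[C@H]1/C=C/[C@H]2[C@H](O[Si](C)(C)C(C)(C)C)CC(=O)[C@@H]2CC#CCCCC(=O)O1 | intermediate
27 | (5Z,8R,11R,12R,13E,15S)-11-[(tert-butyldimethylsilyl)oxy]-9-oxoprosta-5,13-dieno-1,15-lactone | CCCCC[C@H]1/C=C/[C@H]2[C@H](O[Si](C)(C)C(C)(C)C)CC(=O)[C@@H]2C/C=C\CCCC(=O)O1 | intermediate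
28 | (5Z,8R,11R,12R,13E,15S)-11-hydroxy-9-oxoprosta-5,13-dieno-1,15-lactone | CCCCC[C@H]1/C=C/[C@H]2[C@H](O)CC(=O)[C@@H]2C/C=C\CCCC(=O)O1 | intermediate
29 | (5Z,8R,11R,12R,13E,15S)-11-acetoxy-9-oxoprosta-5,13-dieno-1,15-lactone | CCCCC[C@H]1/C=C/[C@H]2[C@H](OC(C)=O)CC(=O)[C@@H]2C/C=C\CCCC(=O)O1 | target

## Step count and risks

Total step count: 17 (vinyl iodide branch, steps 1–4; enone branch, steps 5–8; acid, step 9; propargylic iodide, step 10; trunk, steps 11–17).

Longest linear sequence: 11 steps (steps 1–4 then 11–17; the enone branch 5–8 then 11–17 is equally long), which is 11/17, about 65 % of the total.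

Stereocentres: C15 is set in step 3, C11 in step 5, C12 and C8 in step 11, the 13E alkene in steps 1–2 and the 5Z alkene in step 15.

**Step 11 (three-component coupling).** This is the most demanding operation. The enolate can equilibrate by proton transfer, alkylate twice, or stay unreactive toward the propargylic iodide. The fallback sets out from enolate 21 and comes back at 22. It keeps the conjugate addition but brings in C7 and the alkyne differently. Enolate 21 is trapped at −78 °C with monomeric formaldehyde, a far better electrophile than an alkyl iodide, to give the aldol (2S,3R,4R)-4-[(tert-butyldimethylsilyl)oxy]-2-(hydroxymethyl)-3-[(S,E)-3-[(triethylsilyl)oxy]oct-1-en-1-yl]cyclopentan-1-one F1. Treatment with MsCl and Et3N in CH2Cl2 gives [(1S,2R,3R)-3-[(tert-butyldimethylsilyl)oxy]-5-oxo-2-[(S,E)-3-[(triethylsilyl)oxy]oct-1-en-1-yl]cyclopentyl]methyl methanesulfonate F2, which eliminates in the same flask to the exo-methylene ketone (3R,4R)-4-[(tert-butyldimethylsilyl)oxy]-2-methylidene-3-[(S,E)-3-[(triethylsilyl)oxy]oct-1-en-1-yl]cyclopentan-1-one F3. This enone is locked s-cis and therefore accepts an alkynyl group in a 1,4-addition from dimethyl(prop-1-yn-1-yl)aluminium F4, made beforehand from prop-1-ynylmagnesium bromide and Me2AlCl. Quenching the aluminium enolate with dilute HCl, and equilibrating C8 on silica if needed, gives the more stable trans,trans ketone 22.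

**Step 14 (ring-closing alkyne metathesis).** The product is a strained 13-membered ring holding an alkyne, an E-alkene and a trans ring fusion, so oligomerisation or catalyst death by adventitious water can win. The fallback sets out from 25 and comes back at 27, and avoids the cycloalkyne altogether. Both alkynes of 25 are first semihydrogenated (H2, Pd/CaCO3 poisoned with Pb(OAc)2, quinoline) to the bis-Z diene (S,E)-1-[(1R,2R,5R)-2-[(Z)-but-2-en-1-yl]-5-[(tert-butyldimethylsilyl)oxy]-3-oxocyclopentyl]oct-1-en-3-yl (Z)-hept-5-enoate F5. The ring is then closed by stereoretentive olefin ring-closing metathesis with the ruthenium dithiolate catalyst Ru(=CH-C6H4-2-OiPr)(S2C6H2Cl2)(SIMes) (SIMes = 1,3-dimesitylimidazolidin-2-ylidene) in dilute THF at 40 °C. This catalyst carries the Z geometry of the two reacting alkenes into the product, releases (Z)-but-2-ene, and leaves the hindered E-alkene alone, giving 27 directly.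

**Step 17 (acetylation).** A β-hydroxy or β-acetoxy cyclopentanone can lose the C11 oxygen by E1cB elimination under basic acylation, giving the cyclopentenone. The fallback sets out from 27 and comes back at 29, and does the acetylation while C9 is an alcohol. The ketone of 27 is reduced with LiBH(s-Bu)3 (L-Selectride) in THF at −78 °C, hydride arriving from the face opposite the adjacent C8 chain, to give (5Z,8R,9S,11R,12R,13E,15S)-11-[(tert-butyldimethylsilyl)oxy]-9-hydroxyprosta-5,13-dieno-1,15-lactone F6. Aqueous HF in MeCN gives the diol (5Z,8R,9S,11R,12R,13E,15S)-9,11-dihydroxyprosta-5,13-dieno-1,15-lactone F7. The more accessible 11-hydroxyl (the 9-hydroxyl is shielded by the cis C8 chain) is acetylated with 1.1 equiv Ac2O in pyridine at −20 °C to give (5Z,8R,9S,11R,12R,13E,15S)-11-acetoxy-9-hydroxyprosta-5,13-dieno-1,15-lactone F8. Dess–Martin oxidation of the remaining 9-hydroxyl in CH2Cl2 then gives 29, so the β-acetoxy ketone never meets a base.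

## Further compounds

F1 | step 11 | (2S,3R,4R)-4-[(tert-butyldimethylsilyl)oxy]-2-(hydroxymethyl)-3-[(S,E)-3-[(triethylsilyl)oxy]oct-1-en-1-yl]cyclopentan-1-one | CCCCC[C@H](O[Si](CC)(CC)CC)/C=C/[C@H]1[C@H](O[Si](C)(C)C(C)(C)C)CC(=O)[C@@H]1CO
F2 | step 11 | [(1S,2R,3R)-3-[(tert-butyldimethylsilyl)oxy]-5-oxo-2-[(S,E)-3-[(triethylsilyl)oxy]oct-1-en-1-yl]cyclopentyl]methyl methanesulfonate | CCCCC[C@H](O[Si](CC)(CC)CC)/C=C/[C@H]1[C@H](O[Si](C)(C)C(C)(C)C)CC(=O)[C@@H]1COS(C)(=O)=O
F3 | step 11 | (3R,4R)-4-[(tert-butyldimethylsilyl)oxy]-2-methylidene-3-[(S,E)-3-[(triethylsilyl)oxy]oct-1-en-1-yl]cyclopentan-1-one | CCCCC[C@H](O[Si](CC)(CC)CC)/C=C/[C@H]1[C@H](O[Si](C)(C)C(C)(C)C)CC(=O)C1=C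
F4 | step 11 | dimethyl(prop-1-yn-1-yl)aluminium | CC#C[Al](C)C
F5 | step 14 | (S,E)-1-[(1R,2R,5R)-2-[(Z)-but-2-en-1-yl]-5-[(tert-butyldimethylsilyl)oxy]-3-oxocyclopentyl]oct-1-en-3-yl (Z)-hept-5-enoate | CCCCC[C@H](OC(=O)CCC/C=C\C)/C=C/[C@H]1[C@H](O[Si](C)(C)C(C)(C)C)CC(=O)[C@@H]1C/C=C\C
F6 | step 17 | (5Z,8R,9S,11R,12R,13E,15S)-11-[(tert-butyldimethylsilyl)oxy]-9-hydroxyprosta-5,13-dieno-1,15-lactone | CCCCC[C@H]1/C=C/[C@H]2[C@H](O[Si](C)(C)C(C)(C)C)C[C@H](O)[C@@H]2C/C=C\CCCC(=O)O1
F7 | step 17 | (5Z,8R,9S,11R,12R,13E,15S)-9,11-dihydroxyprosta-5,13-dieno-1,15-lactone | CCCCC[C@H]1/C=C/[C@H]2[C@H](O)C[C@H](O)[C@@H]2C/C=C\CCCC(=O)O1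
F8 | step 17 | (5Z,8R,9S,11R,12R,13E,15S)-11-acetoxy-9-hydroxyprosta-5,13-dieno-1,15-lactone | CCCCC[C@H]1/C=C/[C@H]2[C@H](OC(C)=O)C[C@H](O)[C@@H]2C/C=C\CCCC(=O)O1
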